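The added ligand's binding constant times its charge, 0.240 in alder and 0.720 in oak, counts idle complex per free catalyst.

    catalyst intermediate B → catalyst intermediate C (k1 = 0.0191 s⁻¹)
    reagent + catalyst intermediate A ⇌ catalyst intermediate B (K2 = 5.60 M⁻¹, k2 = 8.31 M⁻¹ s⁻¹)
    catalyst intermediate C → free catalyst + product (k3 = 0.00585 s⁻¹)
    substrate + free catalyst ⇌ catalyst intermediate A (K4 = 71.2 M⁻¹, k4 = 83.8 M⁻¹ s⁻¹)
    free catalyst + added ligand ⇌ idle complex, settled at all times (K5 = 1200 M⁻¹)

the same everywhere: substrate 20 mM; reagent 100 mM; free catalyst 0.20 mM; time 15 h

| flask | added ligand |
|---|---|
| alder | 0.20 mM |
| cedar | 0.30 mM |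
| ash | 0.40 mM |
| oak | 0.60 mM |

- amount of product at the end, in percent of the substrate charged for alder, cedar, ash, oak, in this order
- how that number moves from the first to the last of them (falls, then rises / hardly changes / falls all the way / rises, then falls / rises all the way)

- "hardly changes" means that all values lie within two and a half points (for a concentration: within two and a half percent of the largest)
- run time (alder): 15 h

**Reckoning by hand**

1. First instants. Catalyst intermediate A returns to free catalyst at 1.18 s⁻¹, and catalyst intermediate B returns to catalyst intermediate A at 1.48 s⁻¹. Both are far faster than the forward step at 0.0191 s⁻¹, so both bindings stand at balance. Catalyst intermediate C leaves more slowly than catalyst intermediate B, so it builds up to 3.26 per catalyst intermediate B.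

2. Middle. Reagent falls with each turnover, so it is taken at a mean 90.0% of its charge. Each catalyst intermediate A then stands for 3.15 forms of the working round, itself counted. With s the fraction of the substrate charge left, the round runs at s/(s+h) of its top speed. Here h is the slowing fraction, an apparent Michaelis constant in fractions of the charge: one plus the ligand term, over the substrate binding constant times the substrate charge times that count of forms. With the ligand taken at its charge, h is 0.276 in alder, 0.303 in cedar, 0.330 in ash and 0.384 in oak. At top speed the run would turn over 1.65 charges, the same in each flask on this reckoning.

3. Start against end. At s = 1, alder runs at 78.3% of top speed and oak at 72.3%, a ratio of 1.08. Once s is well under h, speed goes as s/h, and the ratio drifts towards 1.39. The ratio of speeds between the two flasks is larger in the tail than at the start.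

4. End. Integrating gives (1 − s) + h·ln(1/s) = W, solved by repeated substitution. Alder keeps a fraction 0.0745 of its substrate and oak 0.136. As fractions of the substrate charge, product comes to 0.925 in alder, 0.910 in cedar, 0.894 in ash and 0.864 in oak. On this reckoning the row falls all the way, by 0.0618 of the charge from alder to oak.

**Forecast and result**

5. The forecast gives 92.2%, 91%, 89.5% and 86.9%, a row that falls all the way: “More ligand therefore trims the late-stage rate only modestly”.

6. The simulation gives 91.8%, 90.5%, 89.1% and 86.5%, a row that falls all the way.

7. In alder at 15.0 h, the substrate left, 7.9%, stands below h; s/(s+h) gives 22.3% of the catalyst in the round, and catalyst intermediates A, B and C together hold 21.5%. In oak at 15.0 h, 13% of substrate against an h of 38.4% gives 25.7%, the three intermediates hold 25.2%, and idle complex holds 29.5%.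

(The constants used here are assumed; the rest is arithmetic.)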